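## Retrosynthetic overview

1. Target 15 ⇒ primary alcohol 14 (O‑sulfation last) ⇒ terminal alkene 11 + 3‑bromofuran 12 (hydroboration / B‑alkyl Suzuki; the furan ring is bought).
2. 11 ⇒ tertiary alcohol 10 by a dehydrative 1,2‑H / 1,2‑Me shift cascade. In labdane numbering it moves the C10 methyl to C9, sets C8 and C9 from the stereocentres of sclareolide, and leaves the 5(10)‑alkene.
3. 10 ⇒ (+)‑sclareolide 7 + (R)‑4‑allylbutyrolactone 6: the C11–C12 bond is made by anodic decarboxylative cross‑coupling of the two ring‑opened lactones (key step). It is done before the rearrangement because a C11 radical next to the 5(10)‑alkene would undergo a fast 1,2‑vinyl shift.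
4. 6 ⇒ (R)‑epichlorohydrin 1 + diethyl malonate 2 + vinylmagnesium bromide 4 via cyclopropane lactone 3; the side‑chain stereocentre is bought in 1.
5. Ring order: rings A and B are bought in 7 and the furan in 12. Only the auxiliary cyclopropane and γ‑lactone rings of 3 are built (step 1), and they are opened again in steps 2 and 4.

Assumption: the target is written, as in the question, as the neutral hydrogen sulfate; in the flask and on storage it is present as a salt (pyridinium, then sodium) of the same compound.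

Note: the descriptor of the side‑chain stereocentre changes between R and S along the route (6, 9: R; 10, 11: S; 13, 14, 15: R) only because the CIP ranking of its arms changes. No bond to this centre is ever broken.

## Route

Step 1
Reactants: 1 (R)‑epichlorohydrin; 2 diethyl malonate
Product: 3 ethyl (1S,5R)‑2‑oxo‑3‑oxabicyclo[3.1.0]hexane‑1‑carboxylate
Conditions: NaOEt (1.1 equiv), EtOH, 0 °C → reflux, 18 h
Reagents that add atoms: none
Why: Tandem alkylation–cyclopropanation–lactonisation in which the malonate anion opens the epoxide at CH2, the alkoxide closes a new epoxide by displacing chloride, the malonate anion opens that epoxide at CH with inversion (3‑exo‑tet) and the freed alkoxide lactonises, so the bought stereocentre of 1 fixes both centres of the cis‑fused bicycle.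

Step 2
Reactants: 3 ethyl (1S,5R)‑2‑oxo‑3‑oxabicyclo[3.1.0]hexane‑1‑carboxylate; 4 vinylmagnesium bromide
Product: 5 ethyl (3S,4R)‑2‑oxo‑4‑(prop‑2‑en‑1‑yl)oxolane‑3‑carboxylate (trans; any cis C3 epimer converges in step 3)
Conditions: vinylMgBr (1.5 equiv), CuBr·SMe2 (10 mol %), THF, −40 → −20 °C
Reagents that add atoms: none
Why: Copper‑catalysed homoconjugate addition of the Grignard reagent opens the doubly activated cyclopropane at its unsubstituted CH2 in an SN2‑type attack, which leaves the C4 stereocentre untouched.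

Step 3
Reactants: 5 ethyl (3S,4R)‑2‑oxo‑4‑(prop‑2‑en‑1‑yl)oxolane‑3‑carboxylate
Product: 6 (4R)‑4‑(prop‑2‑en‑1‑yl)oxolan‑2‑one
Conditions: LiCl (2 equiv), DMSO/H2O 20:1, 150 °C, 6 h
Reagents that add atoms: none
Why: Krapcho dealkoxycarbonylation removes the ester and with it the labile C3 centre, while the C4 centre is not involved.

Step 4
Reactants: 6 (4R)‑4‑(prop‑2‑en‑1‑yl)oxolan‑2‑one; 7 (+)‑sclareolide (3 equiv)
Product: 10 (1R,2R,4aS,8aS)‑1‑[(3S)‑3‑(hydroxymethyl)hex‑5‑en‑1‑yl]‑2,5,5,8a‑tetramethyldecahydronaphthalen‑2‑ol, via decalin hydroxy‑acid potassium salt 8 (not isolated), via side‑chain hydroxy‑acid potassium salt 9 (not isolated)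
Conditions: KOH (1.05 equiv per lactone), MeOH/H2O 9:1, 60 °C, 3 h; then undivided cell, Pt anode, Pt cathode, 0.25 A cm⁻², 5–10 °C, ca. 2.5 F mol⁻¹, polarity reversed every 60 s
Reagents that add atoms: potassium hydroxide, [K+].[OH-] (K and O enter 8 and 9 only)
Why: Proposed new method: a lactone‑to‑lactone cross‑Kolbe coupling in which both lactones are opened in the cell and the two free γ‑hydroxy carboxylates are co‑oxidised at Pt at high current density to acyloxy radicals that lose CO2 at once, the resulting primary radicals (the β‑branched C11 radical at C9 and the side‑chain C12 radical) being neither β‑oxygenated nor stabilised enough for further oxidation to cations nor set up for fast cyclisation or vinyl shift, so they combine in the dense radical layer at the anode to form the C11–C12 bond without touching any stereocentre, a threefold excess of the cheap sclareolide salt steering the side‑chain radical statistically into the cross product; the closest known reaction type is the mixed Kolbe electrolysis of two simple alkanoic acids, which has not been shown for two unprotected lactone‑derived hydroxy acids or for a terpenoid carboxylate carrying a free tertiary alcohol.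

Step 5
Reactants: 10 (1R,2R,4aS,8aS)‑1‑[(3S)‑3‑(hydroxymethyl)hex‑5‑en‑1‑yl]‑2,5,5,8a‑tetramethyldecahydronaphthalen‑2‑ol
Product: 11 (2S)‑2‑{2‑[(1R,2S)‑1,2,5,5‑tetramethyl‑1,2,3,4,5,6,7,8‑octahydronaphthalen‑1‑yl]ethyl}pent‑4‑en‑1‑ol
Conditions: BF3·OEt2 (3 equiv), CH2Cl2 (0.01 M), −60 → −20 °C, 1–2 h
Reagents that add atoms: none
Why: Lewis‑acid ionisation of the tertiary alcohol starts a stereospecific Wagner–Meerwein (friedo) cascade, known for drimane and labdane C8 cations, in which the 9α‑H shifts to the α face of C8, the 10β‑methyl shifts to the β face of C9 and H‑5 is lost (E1), so the bought C9 and C10 configuration of sclareolide is relayed into the 2S and 1R centres and the tetrasubstituted alkene.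

Step 6
Reactants: 11 (2S)‑2‑{2‑[(1R,2S)‑1,2,5,5‑tetramethyl‑1,2,3,4,5,6,7,8‑octahydronaphthalen‑1‑yl]ethyl}pent‑4‑en‑1‑ol; 12 3‑bromofuran
Product: 14 (2R)‑5‑(furan‑3‑yl)‑2‑{2‑[(1R,2S)‑1,2,5,5‑tetramethyl‑1,2,3,4,5,6,7,8‑octahydronaphthalen‑1‑yl]ethyl}pentan‑1‑ol, via bis‑boryl adduct 13 (not isolated)
Conditions: 9‑BBN (2.4 equiv), THF, 0 °C → rt, 4 h; then 3‑bromofuran (1.5 equiv), Pd(dppf)Cl2 (5 mol %), 3 M NaOH aq, THF, 60 °C
Reagents that add atoms: 9‑borabicyclo[3.3.1]nonane (9‑BBN), B1C2CCCC1CCC2 (boron enters 13 only)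
Why: 9‑BBN hydroborates only the terminal alkene (the tetrasubstituted ring alkene is inert and the free OH is taken up as a borinate by the excess reagent), and the B‑alkyl Suzuki–Miyaura coupling then forms the sp3–sp2 bond to the furan without touching a stereocentre.

Step 7
Reactants: 14 (2R)‑5‑(furan‑3‑yl)‑2‑{2‑[(1R,2S)‑1,2,5,5‑tetramethyl‑1,2,3,4,5,6,7,8‑octahydronaphthalen‑1‑yl]ethyl}pentan‑1‑ol
Product: 15 (2R)‑5‑(furan‑3‑yl)‑2‑{2‑[(1R,2S)‑1,2,5,5‑tetramethyl‑1,2,3,4,5,6,7,8‑octahydronaphthalen‑1‑yl]ethyl}pentyl hydrogen sulfate (target, CNP0377032.3)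
Conditions: SO3·pyridine (3 equiv), pyridine, 0 °C → rt, 3 h
Reagents that add atoms: sulfur trioxide–pyridine complex, [O-]S(=O)(=O)[n+]1ccccc1
Why: O‑sulfation of the only hydroxyl by the mild SO3·pyridine complex, which does not attack the furan or the tetrasubstituted alkene at or below room temperature.

## Compound list

1 | (R)‑epichlorohydrin, (2R)‑2‑(chloromethyl)oxirane | ClC[C@H]1CO1 | starting material
2 | diethyl malonate | CCOC(=O)CC(=O)OCC | starting material
3 | ethyl (1S,5R)‑2‑oxo‑3‑oxabicyclo[3.1.0]hexane‑1‑carboxylate | CCOC(=O)[C@]12C[C@H]1COC2=O | intermediate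
4 | vinylmagnesium bromide | C=C[Mg]Br | starting material
5 | ethyl (3S,4R)‑2‑oxo‑4‑(prop‑2‑en‑1‑yl)oxolane‑3‑carboxylate | CCOC(=O)[C@H]1C(=O)OC[C@@H]1CC=C | intermediate
6 | (4R)‑4‑(prop‑2‑en‑1‑yl)oxolan‑2‑one | C=CC[C@H]1COC(=O)C1 | intermediate
7 | (+)‑sclareolide, (3aR,5aS,9aS,9bR)‑3a,6,6,9a‑tetramethyldecahydronaphtho[2,1‑b]furan‑2(1H)‑one | CC1(C)CCC[C@@]2(C)[C@H]1CC[C@@]1(C)OC(=O)C[C@H]21 | starting material
8 | potassium [(1R,2R,4aS,8aS)‑2‑hydroxy‑2,5,5,8a‑tetramethyldecahydronaphthalen‑1‑yl]acetate | CC1(C)CCC[C@@]2(C)[C@H]1CC[C@@](C)(O)[C@@H]2CC(=O)[O-].[K+] | intermediate (not isolated)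
9 | potassium (3R)‑3‑(hydroxymethyl)hex‑5‑enoate | [K+].[O-]C(=O)C[C@H](CO)CC=C | intermediate (not isolated)
10 | (1R,2R,4aS,8aS)‑1‑[(3S)‑3‑(hydroxymethyl)hex‑5‑en‑1‑yl]‑2,5,5,8a‑tetramethyldecahydronaphthalen‑2‑ol | CC1(C)CCC[C@@]2(C)[C@H]1CC[C@@](C)(O)[C@@H]2CC[C@H](CO)CC=C | intermediate
11 | (2S)‑2‑{2‑[(1R,2S)‑1,2,5,5‑tetramethyl‑1,2,3,4,5,6,7,8‑octahydronaphthalen‑1‑yl]ethyl}pent‑4‑en‑1‑ol | C[C@H]1CCC2=C(CCCC2(C)C)[C@]1(C)CC[C@H](CO)CC=C | intermediate
12 | 3‑bromofuran | Brc1ccoc1 | starting material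
13 | 9‑{(4R)‑4‑[(9‑borabicyclo[3.3.1]nonan‑9‑yloxy)methyl]‑6‑[(1R,2S)‑1,2,5,5‑tetramethyl‑1,2,3,4,5,6,7,8‑octahydronaphthalen‑1‑yl]hexyl}‑9‑borabicyclo[3.3.1]nonane | C[C@H]1CCC2=C(CCCC2(C)C)[C@]1(C)CC[C@H](COB1C2CCCC1CCC2)CCCB1C2CCCC1CCC2 | intermediate (not isolated)
14 | (2R)‑5‑(furan‑3‑yl)‑2‑{2‑[(1R,2S)‑1,2,5,5‑tetramethyl‑1,2,3,4,5,6,7,8‑octahydronaphthalen‑1‑yl]ethyl}pentan‑1‑ol | C[C@H]1CCC2=C(CCCC2(C)C)[C@]1(C)CC[C@H](CO)CCCc1ccoc1 | intermediate
15 | (2R)‑5‑(furan‑3‑yl)‑2‑{2‑[(1R,2S)‑1,2,5,5‑tetramethyl‑1,2,3,4,5,6,7,8‑octahydronaphthalen‑1‑yl]ethyl}pentyl hydrogen sulfate | C[C@H]1CCC2=C(CCCC2(C)C)[C@]1(C)CC[C@@H](CCCc1ccoc1)COS(=O)(=O)O | target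

## Step count and risks

Total step count: 7. Longest linear sequence: 7 steps (1 → 3 → 5 → 6 → 10 → 11 → 14 → 15); 7 and 12 enter without prior steps.

The three steps most likely to fail:

Risk 1, the anodic cross‑coupling of step 4 (the proposed new step). The coupling is statistical, the medium turns bicarbonate‑basic as the carboxylates are consumed, and the hindered C11 radical may partly be over‑oxidised or disproportionate. Unreacted 8 and 9 return to 7 and 6 on acidification and can be recycled. The fallback uses known chemistry, sets out from 6 and 7 (opened to 9 and 8 as in step 4) and comes back at 10. Salt 8 is O‑silylated (TESOTf, 2,6‑lutidine; K2CO3/MeOH work‑up returns the carboxylic acid) to 2‑[(1R,2R,4aS,8aS)‑2,5,5,8a‑tetramethyl‑2‑(triethylsilyloxy)decahydronaphthalen‑1‑yl]acetic acid F1. This is converted (N‑hydroxyphthalimide, DIC, DMAP) into its 1,3‑dioxoisoindolin‑2‑yl ester F2. Salt 9 is treated likewise (TBSCl, imidazole; K2CO3/MeOH) to give (3R)‑3‑{[tert‑butyl(dimethyl)silyl]oxymethyl}hex‑5‑enoic acid F3 and its 1,3‑dioxoisoindolin‑2‑yl ester F4. The two redox‑active esters are joined by the established nickel‑electrocatalytic doubly decarboxylative sp3–sp3 coupling (NiCl2·6H2O, tridentate pyridine‑type ligand, Zn sacrificial anode, DMF, constant current, F2 in excess). The cathodically formed radicals are captured by nickel instead of dimerising freely, giving the bis‑silyl ether tert‑butyl{[(2S)‑2‑{2‑[(1R,2R,4aS,8aS)‑2,5,5,8a‑tetramethyl‑2‑(triethylsilyloxy)decahydronaphthalen‑1‑yl]ethyl}pent‑4‑en‑1‑yl]oxy}dimethylsilane F5. Desilylation with TBAF (THF, 50 °C) gives 10.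

Risk 2, the cationic cascade of step 5. The free primary hydroxyl could trap the C9 or C10 cation as a cyclic ether, simple dehydration could stop at the 8(9)‑alkene, or the shifts could run on toward a clerodane‑type skeleton. The fallback sets out from 10 and comes back at 11. It masks the hydroxyl and starts the cascade from a defined alkene, the substrate type for which this rearrangement is established. Ac2O/pyridine at 0 °C gives the primary acetate [(2S)‑2‑{2‑[(1R,2R,4aS,8aS)‑2‑hydroxy‑2,5,5,8a‑tetramethyldecahydronaphthalen‑1‑yl]ethyl}pent‑4‑en‑1‑yl] acetate F6. SOCl2/pyridine at −40 °C dehydrates it mainly to the exocyclic alkene [(2S)‑2‑{2‑[(1S,4aS,8aS)‑5,5,8a‑trimethyl‑2‑methylidenedecahydronaphthalen‑1‑yl]ethyl}pent‑4‑en‑1‑yl] acetate F7; its endocyclic isomers are not separated because they converge. BF3·OEt2 in CH2Cl2 (−50 → −5 °C) rearranges this to [(2S)‑2‑{2‑[(1R,2S)‑1,2,5,5‑tetramethyl‑1,2,3,4,5,6,7,8‑octahydronaphthalen‑1‑yl]ethyl}pent‑4‑en‑1‑yl] acetate F8. K2CO3/MeOH then gives 11.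

Risk 3, the hydroboration/Suzuki coupling of step 6. 3‑Bromofuran is volatile and a sluggish partner, and the B‑alkyl borane carrying an O‑borinate may protodeboronate. The fallback sets out from 11 and comes back at 14. It replaces boron chemistry by olefin metathesis and reduction. Cross‑metathesis of 11 with 3‑vinylfuran (second‑generation Hoveyda–Grubbs catalyst, CH2Cl2, 40 °C; the tetrasubstituted alkene is inert) gives (2S,4E)‑5‑(furan‑3‑yl)‑2‑{2‑[(1R,2S)‑1,2,5,5‑tetramethyl‑1,2,3,4,5,6,7,8‑octahydronaphthalen‑1‑yl]ethyl}pent‑4‑en‑1‑ol F9. Diimide (2‑nitrobenzenesulfonyl hydrazide, Et3N, rt) saturates only the disubstituted alkene and gives 14.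

Further compounds

F1 | step 4 | 2‑[(1R,2R,4aS,8aS)‑2,5,5,8a‑tetramethyl‑2‑(triethylsilyloxy)decahydronaphthalen‑1‑yl]acetic acid | CC1(C)CCC[C@@]2(C)[C@H]1CC[C@@](C)(O[Si](CC)(CC)CC)[C@@H]2CC(=O)O
F2 | step 4 | 1,3‑dioxoisoindolin‑2‑yl 2‑[(1R,2R,4aS,8aS)‑2,5,5,8a‑tetramethyl‑2‑(triethylsilyloxy)decahydronaphthalen‑1‑yl]acetate | CC1(C)CCC[C@@]2(C)[C@H]1CC[C@@](C)(O[Si](CC)(CC)CC)[C@@H]2CC(=O)ON1C(=O)c2ccccc2C1=O
F3 | step 4 | (3R)‑3‑{[tert‑butyl(dimethyl)silyl]oxymethyl}hex‑5‑enoic acid | OC(=O)C[C@H](CO[Si](C)(C)C(C)(C)C)CC=C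
F4 | step 4 | 1,3‑dioxoisoindolin‑2‑yl (3R)‑3‑{[tert‑butyl(dimethyl)silyl]oxymethyl}hex‑5‑enoate | O=C(C[C@H](CO[Si](C)(C)C(C)(C)C)CC=C)ON1C(=O)c2ccccc2C1=O
F5 | step 4 | tert‑butyl{[(2S)‑2‑{2‑[(1R,2R,4aS,8aS)‑2,5,5,8a‑tetramethyl‑2‑(triethylsilyloxy)decahydronaphthalen‑1‑yl]ethyl}pent‑4‑en‑1‑yl]oxy}dimethylsilane | CC1(C)CCC[C@@]2(C)[C@H]1CC[C@@](C)(O[Si](CC)(CC)CC)[C@@H]2CC[C@H](CO[Si](C)(C)C(C)(C)C)CC=C
F6 | step 5 | [(2S)‑2‑{2‑[(1R,2R,4aS,8aS)‑2‑hydroxy‑2,5,5,8a‑tetramethyldecahydronaphthalen‑1‑yl]ethyl}pent‑4‑en‑1‑yl] acetate | CC1(C)CCC[C@@]2(C)[C@H]1CC[C@@](C)(O)[C@@H]2CC[C@H](COC(C)=O)CC=C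
F7 | step 5 | [(2S)‑2‑{2‑[(1S,4aS,8aS)‑5,5,8a‑trimethyl‑2‑methylidenedecahydronaphthalen‑1‑yl]ethyl}pent‑4‑en‑1‑yl] acetate | CC1(C)CCC[C@@]2(C)[C@H]1CCC(=C)[C@@H]2CC[C@H](COC(C)=O)CC=C
F8 | step 5 | [(2S)‑2‑{2‑[(1R,2S)‑1,2,5,5‑tetramethyl‑1,2,3,4,5,6,7,8‑octahydronaphthalen‑1‑yl]ethyl}pent‑4‑en‑1‑yl] acetate | C[C@H]1CCC2=C(CCCC2(C)C)[C@]1(C)CC[C@H](COC(C)=O)CC=C
F9 | step 6 | (2S,4E)‑5‑(furan‑3‑yl)‑2‑{2‑[(1R,2S)‑1,2,5,5‑tetramethyl‑1,2,3,4,5,6,7,8‑octahydronaphthalen‑1‑yl]ethyl}pent‑4‑en‑1‑ol | C[C@H]1CCC2=C(CCCC2(C)C)[C@]1(C)CC[C@H](CO)C/C=C/c1ccoc1
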